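1. The pitfall is to compare target in percent of the substrate charged: the autumn run reads 12.0% at 50.0 min and the noon run 8.3% at 50.0 min, yet these two runs reacted different parts of their substrate.

| flask | substrate | reagent in the second phase | remark | time | volume of the second phase over the first |
|---|---|---|---|---|---|
| autumn | 39 mM | 29.4 mM | run made earlier |  |  |
| noon | 62 mM | 29.4 mM | run made earlier |  |  |
| flask | 28 mM | 29.4 mM |  | 50 min | 0.25 |

| run | time / min | target / % | substrate / % |
|---|---|---|---|
| autumn | 8.00 | 22.9 | 24.5 |
| autumn | 15.0 | 17.0 | 24.8 |
| autumn | 20.0 | 15.7 | 23.7 |
| autumn | 30.0 | 13.3 | 24.5 |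
| autumn | 40.0 | 12.9 | 24.9 |
| autumn | 50.0 | 12.0 | 24.3 |
| noon | 4.00 | 22.7 | 52.6 |
| noon | 6.00 | 17.5 | 52.4 |
| noon | 10.0 | 12.0 | 52.6 |
| noon | 15.0 | 11.2 | 52.6 |
| noon | 20.0 | 8.8 | 52.8 |
| noon | 30.0 | 8.3 | 52.9 |
| noon | 50.0 | 8.3 | 52.6 |

(each reading ± 0.5 percentage points)

- in the second phase: reagent in the second phase; everything else is in the first
- charges count per volume of the first phase; a concentration in a rate is the amount of a species over the volume of its own phase; every rate counts per litre of the first phase
- the earlier runs were read with a standard deviation of 0.5 percentage points
- candidate steps: reagent in the reaction phase <-> reagent in the second phase; substrate + reagent in the reaction phase -> target; target -> over-reaction product; target <-> isomer of the product; reagent in the reaction phase <-> dormant form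
- the earlier runs hold the two phases in the same ratio of volumes as the flask asked about

- how much target there is at 50 min, in percent of the substrate charged
- part of the substrate charged that has reacted at 50 min

2. A bench rule of thumb says that substrate reacts one to one with the reagent charge, the reagent being the limiting reagent. Reagent charge over substrate charge is 75.4% in the autumn run and 47.4% in the noon run, and the readings show 75.7% and 47.4% reacted.

3. The rule stops where that ratio passes one. In the flask it is 1.05, with more reagent charged than substrate, so this reckoning caps the reacted part at 100% and makes substrate the limiting one.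

4. At 50.0 min the readings of the autumn run give 15.9% and those of the noon run 17.5%: this is the clock share, target per substrate reacted at one time.

5. With the reacted part at its cap, this reckoning puts target in the flask at 15.9% to 17.5% at 50 min.

6. The forecast says 18% of target and 99% reacted, a little higher on target: “the flask may sit slightly above the plateau”.

The flask gives 16.0% of target, with >99.9% reacted.

    reagent in the reaction phase ⇌ reagent in the second phase, rate k1*([reagent in the reaction phase] - [reagent in the second phase]/K1) per volume of the first phase (partition coefficient = 0.410, kL = 0.00300 s⁻¹)
    substrate + reagent in the reaction phase → target (k = 1.90 M⁻¹ s⁻¹)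
    target → over-reaction product (k = 4.70 × 10⁻⁴ s⁻¹)
    target ⇌ isomer of the product (K = 2.90, k = 0.00360 s⁻¹)
    reagent in the reaction phase ⇌ dormant form (K = 0.390, k = 1.70 × 10⁻⁴ s⁻¹)

The forecast stands within its margin, and the flask at 50 min holds 0.017% of its substrate charged, so the clock shares of the two runs give 15.9% to 17.5% of target against the 16.0% found. The neighbouring flask is the same flask read at 12 min, with 98.5% reacted. The noon run's clock share, from its readings, is 25.3% at 10.0 min and 23.6% at 15.0 min, both higher than its 17.5% at 50.0 min, and on that reacted part these give 23.2% to 24.9%. That neighbouring flask holds 24.0% of target.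

The data come from a simulation for an exercise, noise included.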